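The flavonol is cut across its pyranone ring (ring C) at C3–C4 and O1–C2. C4 sits ortho to the ring oxygen O1 on the fully substituted A ring, so it can enter as an aldehyde carbon next to a free phenol. C2 and C3, with the catechol B ring on C2, come from an aroyl sulfoxonium ylide. One rhodium-catalysed operation makes both bonds and closes ring C. The aldehyde partner is a pentaoxygenated salicylaldehyde (2-OH, 3,5-OMe, 4,6-OBn) built from syringol. The C3 hydroxyl is added afterwards, and four benzyl ethers are removed last.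

Key step: step 8

Remark: the target has no stereocentre and its SMILES carries no stereodescriptor, so there is no enantiomer to control.

Step 1
Reactants: 1 2,6-dimethoxyphenol (syringol)
Product: 2 2-(benzyloxy)-1,3-dimethoxybenzene
Conditions: BnBr (1.1 equiv), K2CO3, DMF, 60 °C
Reagents that add atoms: benzyl bromide BrCc1ccccc1
Why: Williamson ether synthesis on the phenoxide; the benzyl group masks the future 7-OH and should survive every step up to the final hydrogenolysis.

Step 2
Reactants: 2 2-(benzyloxy)-1,3-dimethoxybenzene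
Product: 3 3-(benzyloxy)-1,5-dibromo-2,4-dimethoxybenzene
Conditions: NBS (2.2 equiv), MeCN, 0 °C → rt, dark
Reagents that add atoms: N-bromosuccinimide O=C1CCC(=O)N1Br
Why: Electrophilic aromatic bromination; each position next to a methoxy group is ortho to one methoxy and para to the other, whereas the third C–H is activated only by the twisted central benzyloxy group, so the symmetric dibromide should form by analogy with 1,2,3-trimethoxybenzene.

Step 3
Reactants: 3 3-(benzyloxy)-1,5-dibromo-2,4-dimethoxybenzene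
Product: 4 5-(benzyloxy)-4,6-dimethoxybenzene-1,3-diol
Conditions: Pd2(dba)3 (2 mol %), tBuXPhos (8 mol %), KOH (6 equiv), 1,4-dioxane/H2O, 100 °C, Ar; then aq. HCl
Reagents that add atoms: potassium hydroxide [K+].[OH-]
Why: Palladium-catalysed hydroxylation of aryl bromides with hydroxide (Buchwald-type C–O coupling); the bulky biaryl phosphine should drive C–O reductive elimination at both C–Br bonds and hold back diaryl ether formation, and the methyl and benzyl ethers are inert to hot hydroxide.

Step 4
Reactants: 4 5-(benzyloxy)-4,6-dimethoxybenzene-1,3-diol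
Product: 6 4-(benzyloxy)-2,6-dihydroxy-3,5-dimethoxybenzaldehyde, via aryl iminium chloride 5 (not isolated)
Conditions: POCl3 (1.3 equiv)/DMF (preformed), MeCN, 0 °C → rt; then H2O, 50 °C
Reagents that add atoms: N,N-dimethylformamide CN(C)C=O; water O
Why: Vilsmeier–Haack formylation; the only ring C–H is ortho to both hydroxyls and para to the benzyloxy group (a phloroglucinol-type carbon), so it is strongly nucleophilic and the regiochemistry is unambiguous.

Step 5
Reactants: 6 4-(benzyloxy)-2,6-dihydroxy-3,5-dimethoxybenzaldehyde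
Product: 7 4,6-bis(benzyloxy)-2-hydroxy-3,5-dimethoxybenzaldehyde
Conditions: BnBr (1.05 equiv), K2CO3 (1.1 equiv), acetone, rt → 45 °C
Reagents that add atoms: benzyl bromide BrCc1ccccc1
Why: Williamson mono-O-benzylation; the two hydroxyls are equivalent by symmetry, and once one is alkylated the other is held in a hydrogen bond to the formyl oxygen, which should slow a second alkylation with one equivalent of halide and a weak base.

Step 6
Reactants: 8 3,4-dihydroxybenzoic acid
Product: 10 3,4-bis(benzyloxy)benzoic acid, via benzyl ester 9 (not isolated)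
Conditions: BnBr (3.5 equiv), K2CO3, DMF, 60 °C; then NaOH, MeOH/H2O, 70 °C; then aq. HCl
Reagents that add atoms: benzyl bromide BrCc1ccccc1; sodium hydroxide [Na+].[OH-]
Why: Exhaustive Williamson and carboxylate O-benzylation followed by saponification of the benzyl ester in the same flask; aryl benzyl ethers do not react with hydroxide.

Step 7
Reactants: 10 3,4-bis(benzyloxy)benzoic acid; 11 trimethylsulfoxonium iodide
Product: 14 1-[3,4-bis(benzyloxy)phenyl]-2-[dimethyl(oxo)-λ6-sulfanylidene]ethanone, via acid chloride 12 (not isolated), via dimethylsulfoxonium methylide 13 (not isolated)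
Conditions: 10, (COCl)2, DMF (cat.), CH2Cl2, 0 °C → rt, evaporate; 11 (3 equiv), KOtBu (3 equiv), THF, reflux; then 12 in THF, 0 °C → rt
Reagents that add atoms: none
Why: Acyl chloride formation followed by C-acylation of the Corey–Chaykovsky ylide; a second equivalent of methylide deprotonates the acylsulfoxonium salt to the carbonyl-stabilised ylide, which should be isolable as a stable solid.

Step 8
Reactants: 7 4,6-bis(benzyloxy)-2-hydroxy-3,5-dimethoxybenzaldehyde; 14 1-[3,4-bis(benzyloxy)phenyl]-2-[dimethyl(oxo)-λ6-sulfanylidene]ethanone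
Product: 16 5,7-bis(benzyloxy)-2-[3,4-bis(benzyloxy)phenyl]-6,8-dimethoxy-4H-chromen-4-one, via diketone 15 (not isolated)
Conditions: 14 (1.5 equiv), [Cp*RhCl2]2 (5 mol %), AgSbF6 (20 mol %), PivOH (1 equiv), DCE, 80 °C; then p-TsOH·H2O (0.2 equiv), 80 °C
Reagents that add atoms: none
Why: Cationic Cp*Rh(III) binds the phenoxide of 7 and cleaves the formyl C–H by carboxylate-assisted metalation to a five-membered acyl rhodacycle; ylide 14 then coordinates through carbon, expels DMSO to give a rhodium carbene, the acyl group migrates onto the carbene carbon to form C3–C4, and protonolysis releases diketone 15 and returns the catalyst. The closest known reaction type is the redox-neutral Rh(III)-catalysed annulation of salicylaldehydes with aroyl sulfoxonium ylides or diazo ketones to flavones and chromones. Ring C then closes by 6-exo-trig addition of the phenol oxygen (O1) to the B-ring ketone carbon (C2), followed by acid-promoted loss of water. No stereocentre is formed. The step needs carbene insertion to outrun CO extrusion from the di-ortho-substituted acyl rhodium and ketone-directed self-annulation of the ylide; the A ring of 7 has no aryl C–H, the chelating phenoxide keeps the acyl group on the metal, excess ylide at moderate temperature favours insertion, and the regiochemistry is fixed because the carbene carbon can only become C3 with its aryl ketone carbon as C2.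

Step 9
Reactants: 16 5,7-bis(benzyloxy)-2-[3,4-bis(benzyloxy)phenyl]-6,8-dimethoxy-4H-chromen-4-one
Product: 19 5,7-bis(benzyloxy)-2-[3,4-bis(benzyloxy)phenyl]-3-hydroxy-6,8-dimethoxy-4H-chromen-4-one, via 3-lithioflavone 17 (not isolated), via flavone-3-boronate 18 (not isolated)
Conditions: LDA (1.5 equiv), THF, −78 °C; B(OMe)3 (3 equiv), −78 → 0 °C; then AcOH, 30% H2O2, 0 °C → rt
Reagents that add atoms: hydrogen peroxide OO
Why: Regioselective C3 lithiation of the flavone (its only vinylic C–H, α to the carbonyl), borylation, and oxidative C–B to C–O cleavage by 1,2-migration to peroxide oxygen; aryl benzyl ethers should tolerate LDA at −78 °C and buffered peroxide.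

Step 10
Reactants: 19 5,7-bis(benzyloxy)-2-[3,4-bis(benzyloxy)phenyl]-3-hydroxy-6,8-dimethoxy-4H-chromen-4-one
Product: 20 3,5,7,3',4'-pentahydroxy-6,8-dimethoxyflavone
Conditions: H2 (1 atm), 10% Pd/C, THF/MeOH, rt
Reagents that add atoms: none
Why: Catalytic hydrogenolysis of four aryl benzyl ethers; the methyl ethers and the tetrasubstituted enol-type C2=C3 bond of the flavonol should be untouched at balloon pressure.

Compound list

1 | 2,6-dimethoxyphenol (syringol) | COc1cccc(OC)c1O | starting material
2 | 2-(benzyloxy)-1,3-dimethoxybenzene | COc1cccc(OC)c1OCc1ccccc1 | intermediate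
3 | 3-(benzyloxy)-1,5-dibromo-2,4-dimethoxybenzene | COc1c(Br)cc(Br)c(OC)c1OCc1ccccc1 | intermediate
4 | 5-(benzyloxy)-4,6-dimethoxybenzene-1,3-diol | COc1c(O)cc(O)c(OC)c1OCc1ccccc1 | intermediate
5 | N-{[4-(benzyloxy)-2,6-dihydroxy-3,5-dimethoxyphenyl]methylidene}-N-methylmethanaminium chloride (aryl iminium chloride, not isolated) | COc1c(O)c(C=[N+](C)C)c(O)c(OC)c1OCc1ccccc1.[Cl-] | intermediate
6 | 4-(benzyloxy)-2,6-dihydroxy-3,5-dimethoxybenzaldehyde | COc1c(O)c(C=O)c(O)c(OC)c1OCc1ccccc1 | intermediate
7 | 4,6-bis(benzyloxy)-2-hydroxy-3,5-dimethoxybenzaldehyde | COc1c(O)c(C=O)c(OCc2ccccc2)c(OC)c1OCc1ccccc1 | intermediate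
8 | 3,4-dihydroxybenzoic acid | OC(=O)c1ccc(O)c(O)c1 | starting material
9 | benzyl 3,4-bis(benzyloxy)benzoate (not isolated) | O=C(OCc1ccccc1)c1ccc(OCc2ccccc2)c(OCc2ccccc2)c1 | intermediate
10 | 3,4-bis(benzyloxy)benzoic acid | OC(=O)c1ccc(OCc2ccccc2)c(OCc2ccccc2)c1 | intermediate
11 | trimethylsulfoxonium iodide | C[S+](C)(C)=O.[I-] | starting material
12 | 3,4-bis(benzyloxy)benzoyl chloride (not isolated) | O=C(Cl)c1ccc(OCc2ccccc2)c(OCc2ccccc2)c1 | intermediate
13 | dimethylsulfoxonium methylide (not isolated) | CS(C)(=O)=C | intermediate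
14 | 1-[3,4-bis(benzyloxy)phenyl]-2-[dimethyl(oxo)-λ6-sulfanylidene]ethanone | CS(C)(=O)=CC(=O)c1ccc(OCc2ccccc2)c(OCc2ccccc2)c1 | intermediate
15 | 1-[4,6-bis(benzyloxy)-2-hydroxy-3,5-dimethoxyphenyl]-3-[3,4-bis(benzyloxy)phenyl]propane-1,3-dione (not isolated) | COc1c(O)c(C(=O)CC(=O)c2ccc(OCc3ccccc3)c(OCc3ccccc3)c2)c(OCc2ccccc2)c(OC)c1OCc1ccccc1 | intermediate
16 | 5,7-bis(benzyloxy)-2-[3,4-bis(benzyloxy)phenyl]-6,8-dimethoxy-4H-chromen-4-one | COc1c(OCc2ccccc2)c(OC)c2oc(-c3ccc(OCc4ccccc4)c(OCc4ccccc4)c3)cc(=O)c2c1OCc1ccccc1 | intermediate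
17 | {5,7-bis(benzyloxy)-2-[3,4-bis(benzyloxy)phenyl]-6,8-dimethoxy-4-oxo-4H-chromen-3-yl}lithium (not isolated) | COc1c(OCc2ccccc2)c(OC)c2oc(-c3ccc(OCc4ccccc4)c(OCc4ccccc4)c3)c([Li])c(=O)c2c1OCc1ccccc1 | intermediate
18 | dimethyl {5,7-bis(benzyloxy)-2-[3,4-bis(benzyloxy)phenyl]-6,8-dimethoxy-4-oxo-4H-chromen-3-yl}boronate (not isolated) | COc1c(OCc2ccccc2)c(OC)c2oc(-c3ccc(OCc4ccccc4)c(OCc4ccccc4)c3)c(B(OC)OC)c(=O)c2c1OCc1ccccc1 | intermediate
19 | 5,7-bis(benzyloxy)-2-[3,4-bis(benzyloxy)phenyl]-3-hydroxy-6,8-dimethoxy-4H-chromen-4-one | COc1c(OCc2ccccc2)c(OC)c2oc(-c3ccc(OCc4ccccc4)c(OCc4ccccc4)c3)c(O)c(=O)c2c1OCc1ccccc1 | intermediate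
20 | 3,5,7,3',4'-pentahydroxy-6,8-dimethoxyflavone (achiral) | COc1c(O)c(OC)c2oc(-c3ccc(O)c(O)c3)c(O)c(=O)c2c1O | target

Total step count: 10 (steps 1–5 to the aldehyde, steps 6–7 to the ylide, steps 8–10 after convergence).
Longest linear sequence: 8 steps (1, 2, 3, 4, 5, 8, 9, 10).

Steps most likely to fail

Step 8. The crowded acyl rhodium may lose CO before the carbene inserts, or the ylide may be consumed by its own ketone-directed annulation. The fallback reaches the same diketone without C–H activation. Setting out from 7, methylmagnesium bromide (3 equiv, THF, 0 °C) should add to the aldehyde to give racemic 1-[4,6-bis(benzyloxy)-2-hydroxy-3,5-dimethoxyphenyl]ethan-1-ol F1. MnO2 in CH2Cl2 should oxidise the benzylic alcohol to 1-[4,6-bis(benzyloxy)-2-hydroxy-3,5-dimethoxyphenyl]ethan-1-one F2. Its lithium dianion (LiHMDS, 3.5 equiv, THF, −78 °C) is then C-acylated with acid chloride 12, made from 10 as in step 7 (a one-flask Baker–Venkataraman variant), to give diketone 15. Cyclodehydration with catalytic p-TsOH in toluene at 80 °C returns to the route at 16.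

Step 9. Lithiation may be incomplete, the 3-lithio species may ring-open to an ynone phenoxide on warming, or a benzylic ether position may be metalated. The fallback oxidises the C2=C3 bond directly. Setting out from 16, dimethyldioxirane (acetone/CH2Cl2, 0 °C → rt) should give racemic cis-fused 4,6-bis(benzyloxy)-1a-[3,4-bis(benzyloxy)phenyl]-3,5-dimethoxy-1a,7a-dihydro-7H-oxireno[2,3-b]chromen-7-one F3. Catalytic p-TsOH in CH2Cl2 should open the epoxide at C2 and, after loss of the C3 proton, return to the route at 19.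

Step 3. The coupling may stall after the first C–O bond, the bromide may be reduced, or the phenoxide product may couple with remaining bromide to give aryl ethers. The fallback forms C–B bonds first. Setting out from 3, Miyaura borylation (B2pin2 2.5 equiv, Pd(dppf)Cl2, KOAc, 1,4-dioxane, 90 °C) should give 2,2'-[5-(benzyloxy)-4,6-dimethoxy-1,3-phenylene]bis(4,4,5,5-tetramethyl-1,3,2-dioxaborolane) F4. Oxidation with 30% H2O2 and aqueous NaOH in THF at 0 °C returns to the route at 4.

Further compounds

F1 | step 8 | 1-[4,6-bis(benzyloxy)-2-hydroxy-3,5-dimethoxyphenyl]ethan-1-ol (racemic, carbinol centre unspecified) | COc1c(O)c(C(C)O)c(OCc2ccccc2)c(OC)c1OCc1ccccc1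
F2 | step 8 | 1-[4,6-bis(benzyloxy)-2-hydroxy-3,5-dimethoxyphenyl]ethan-1-one | COc1c(O)c(C(C)=O)c(OCc2ccccc2)c(OC)c1OCc1ccccc1
F3 | step 9 | 4,6-bis(benzyloxy)-1a-[3,4-bis(benzyloxy)phenyl]-3,5-dimethoxy-1a,7a-dihydro-7H-oxireno[2,3-b]chromen-7-one (racemic, cis-fused, one enantiomer drawn) | O=C1[C@H]2O[C@@]2(c2ccc(OCc3ccccc3)c(OCc3ccccc3)c2)Oc2c(OC)c(OCc3ccccc3)c(OC)c(OCc3ccccc3)c21
F4 | step 3 | 2,2'-[5-(benzyloxy)-4,6-dimethoxy-1,3-phenylene]bis(4,4,5,5-tetramethyl-1,3,2-dioxaborolane) | COc1c(B2OC(C)(C)C(C)(C)O2)cc(B2OC(C)(C)C(C)(C)O2)c(OC)c1OCc1ccccc1
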